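**Plan**

- Target 15 is an achiral bibenzyl. Ring A (C1–C6, bridge on C1) has methoxy groups on C3 and C5 and a prenyl group (C1''H2–C2''H=C3''Me2) on C4; ring B (C1'–C6') has 2'-OMe, 3'-OH and 4'-OAc.
- Enabling feature: ring A C4 lies between the oxygens on C3 and C5, so the prenyl chain plus one of these oxygens is the ring-opened form of a 2,2-dimethyl-2H-chromene fused to ring A (bonds C4–C1'' and O–C3'').
- Cuts, in retrosynthetic order: the 4'-O–acetyl bond and the ring B MOM groups; the two ring A O–CH3 bonds, around a reconnection of O to C3'' (pyran); C4–C1'' and O–C3'' together (enal annulation of a symmetric resorcinol); the bridge C–C bond as an olefin (phosphonate plus aldehyde).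
- Forward: Horner–Wadsworth–Emmons union of the two arenes; one hydrogenation (bridge saturated, ring A phenols freed); pyran ring closed on ring A with 3-methylbut-2-enal; O-methylation; Li/NH3 opening to the ortho-prenylphenol; second O-methylation; MOM removal; mono-acetylation at 4'-O.
- Stereochemistry: none to set. The target has no stereocentre, its only olefin carries two identical methyl groups, and the E geometry of the stilbene is erased by hydrogenation.

Key step: step 6

Remark: locants are ring A C1–C6 (bridge on C1), ring B C1'–C6' (bridge on C1') and prenyl C1''–C3''; phenoxides and the phosphonate carbanion formed by simple deprotonation are treated as forms of their parent compounds and carry no number.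

**Route**

Step 1
Reactants: 1 3,5-bis(benzyloxy)benzyl bromide
Product: 2 diethyl [3,5-bis(benzyloxy)benzyl]phosphonate
Conditions: P(OEt)3 (neat), 140 °C; excess phosphite removed in vacuo
Reagents that add atoms: triethyl phosphite, CCOP(OCC)OCC
Why: The Michaelis–Arbuzov reaction of a primary benzylic bromide with triethyl phosphite is reliable, and the benzyl ethers are inert to it.

Step 2
Reactants: 3 2,3,4-trihydroxybenzaldehyde
Product: 4 2-hydroxy-3,4-bis(methoxymethoxy)benzaldehyde
Conditions: MOMCl (2.2 equiv), i-Pr2NEt, CH2Cl2–DMF, 0 °C to rt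
Reagents that add atoms: chloromethyl methyl ether, COCCl
Why: Williamson-type O-alkylation under amine base protects the C3 and C4 phenols, while the C2 phenol, held in a hydrogen bond to the formyl oxygen, is too weakly nucleophilic to react with the limited amount of reagent.

Step 3
Reactants: 4 2-hydroxy-3,4-bis(methoxymethoxy)benzaldehyde
Product: 5 2-methoxy-3,4-bis(methoxymethoxy)benzaldehyde
Conditions: MeI, K2CO3, DMF, rt to 40 °C
Reagents that add atoms: iodomethane, CI
Why: Williamson O-methylation of the chelated ortho-formyl phenol goes to completion with K2CO3 in a dipolar aprotic solvent, and the MOM acetals are stable to base.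

Step 4
Reactants: 2 diethyl [3,5-bis(benzyloxy)benzyl]phosphonate; 5 2-methoxy-3,4-bis(methoxymethoxy)benzaldehyde
Product: 6 1-{(E)-2-[3,5-bis(benzyloxy)phenyl]ethenyl}-2-methoxy-3,4-bis(methoxymethoxy)benzene
Conditions: KOtBu, THF, 0 °C to rt
Reagents that add atoms: none
Why: The Horner–Wadsworth–Emmons olefination of a benzylic phosphonate with an aryl aldehyde should give the E stilbene, whose geometry is irrelevant because the olefin is saturated in the next step.

Step 5
Reactants: 6 1-{(E)-2-[3,5-bis(benzyloxy)phenyl]ethenyl}-2-methoxy-3,4-bis(methoxymethoxy)benzene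
Product: 7 5-{2-[2-methoxy-3,4-bis(methoxymethoxy)phenyl]ethyl}benzene-1,3-diol
Conditions: H2 (1 atm), 10% Pd/C, EtOAc–EtOH, rt
Reagents that add atoms: none
Why: Heterogeneous catalytic hydrogenation saturates the stilbene olefin and hydrogenolyses both benzyl ethers in one operation, while MOM acetals and aryl methyl ethers are untouched under neutral conditions, so the bridge is saturated before any other olefin exists.

Step 6
Reactants: 7 5-{2-[2-methoxy-3,4-bis(methoxymethoxy)phenyl]ethyl}benzene-1,3-diol; 8 3-methylbut-2-enal
Product: 10 7-{2-[2-methoxy-3,4-bis(methoxymethoxy)phenyl]ethyl}-2,2-dimethyl-2H-chromen-5-ol, via ortho-quinone methide dienone 9 (not isolated)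
Conditions: 8 (1.2 equiv), ethylenediammonium diacetate (10 mol %), toluene, 110 °C
Reagents that add atoms: none
Why: Ethylenediammonium diacetate turns enal 8 into an iminium ion that is attacked, in a Knoevenagel-type condensation, by ring A C4 (the carbon ortho to both hydroxyls), and loss of the amine leaves the ortho-quinone methide dienone 9 with the new C4–C1'' bond in place. The 1-oxatriene of 9 (O=C3–C4=C1''–C2''=C3'') then closes the 2H-pyran ring by a thermal disrotatory 6π-oxa-electrocyclisation that forms the O–C3'' bond and restores the aromaticity of ring A. The closest known reaction type is the amine-salt-mediated chromenylation (formal [3+3] annulation) of 5-alkylresorcinols with α,β-unsaturated aldehydes. No stereocentre arises, because the only new sp3 carbon, C3'', carries two methyl groups. The step needs site selectivity for C4 over C2 and C6 and mono- over double annulation: C4 is the position activated by two ortho hydroxyls, which is where 5-alkylresorcinols are known to react in this annulation, the mirror plane through C1 and C4 makes both hydroxyls lead to the same chromene, and a near-stoichiometric charge of 8 holds back a second ring closure on the remaining phenol. Ring B has no free phenol and the bridge no olefin, so neither can compete.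

Step 7
Reactants: 10 7-{2-[2-methoxy-3,4-bis(methoxymethoxy)phenyl]ethyl}-2,2-dimethyl-2H-chromen-5-ol
Product: 11 5-methoxy-7-{2-[2-methoxy-3,4-bis(methoxymethoxy)phenyl]ethyl}-2,2-dimethyl-2H-chromene
Conditions: MeI, K2CO3, acetone, reflux
Reagents that add atoms: iodomethane, CI
Why: Williamson O-methylation of the single free phenol is unambiguous, and the chromene olefin and MOM acetals are inert to carbonate and iodomethane.

Step 8
Reactants: 11 5-methoxy-7-{2-[2-methoxy-3,4-bis(methoxymethoxy)phenyl]ethyl}-2,2-dimethyl-2H-chromene
Product: 12 3-methoxy-5-{2-[2-methoxy-3,4-bis(methoxymethoxy)phenyl]ethyl}-2-(3-methylbut-2-en-1-yl)phenol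
Conditions: Li (2.5–3 equiv), NH3(l)–THF, −78 °C, short contact; then solid NH4Cl
Reagents that add atoms: none
Why: In this dissolving-metal (Birch-type) reductive cleavage, electron transfer into the aryl-conjugated C1''=C2'' olefin expels the allylic phenoxide from C3'', a second electron gives the allyl anion, and ammonia protonates it at the benzylic terminus C1'' to leave the C2''=C3'' prenyl olefin, which is the established behaviour of 2,2-dimethyl-2H-chromenes, while MOM acetals, aryl methyl ethers and the alcohol-free arenes should withstand a short exposure at −78 °C.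

Step 9
Reactants: 12 3-methoxy-5-{2-[2-methoxy-3,4-bis(methoxymethoxy)phenyl]ethyl}-2-(3-methylbut-2-en-1-yl)phenol
Product: 13 1-{2-[3,5-dimethoxy-4-(3-methylbut-2-en-1-yl)phenyl]ethyl}-2-methoxy-3,4-bis(methoxymethoxy)benzene
Conditions: MeI, K2CO3, DMF, rt
Reagents that add atoms: iodomethane, CI
Why: Williamson O-methylation of the ortho-prenylphenol in a dipolar aprotic solvent overcomes the flanking substituent, and capping this oxygen also removes any later chance of acid-induced chroman formation.

Step 10
Reactants: 13 1-{2-[3,5-dimethoxy-4-(3-methylbut-2-en-1-yl)phenyl]ethyl}-2-methoxy-3,4-bis(methoxymethoxy)benzene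
Product: 14 4-{2-[3,5-dimethoxy-4-(3-methylbut-2-en-1-yl)phenyl]ethyl}-3-methoxybenzene-1,2-diol
Conditions: 3 M aq. HCl (few equiv), MeOH, rt to 40 °C, under argon; the catechol is used directly
Reagents that add atoms: none
Why: Acid-catalysed acetal exchange with methanol removes both aryl MOM groups under conditions mild enough for a trisubstituted olefin that has no neighbouring free phenol to cyclise onto.

Step 11
Reactants: 14 4-{2-[3,5-dimethoxy-4-(3-methylbut-2-en-1-yl)phenyl]ethyl}-3-methoxybenzene-1,2-diol
Product: 15 4-{2-[3,5-dimethoxy-4-(3-methylbut-2-en-1-yl)phenyl]ethyl}-2-hydroxy-3-methoxyphenyl acetate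
Conditions: Ac2O (1.0 equiv), pyridine, CH2Cl2, −20 to 0 °C
Reagents that add atoms: acetic anhydride, CC(=O)OC(C)=O
Why: Kinetic O-acylation with pyridine as nucleophilic catalyst should pick the 4'-hydroxyl, which has an ortho hydrogen, over the 3'-hydroxyl, which is flanked by the 2'-methoxy group and the 4'-oxygen; one equivalent of anhydride limits diacetate formation, and the 4'-ester is also the less crowded of the two monoacetates should acyl migration occur.

**Compound list**

1 | 3,5-bis(benzyloxy)benzyl bromide | BrCc1cc(OCc2ccccc2)cc(OCc2ccccc2)c1 | starting material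
2 | diethyl [3,5-bis(benzyloxy)benzyl]phosphonate | CCOP(=O)(Cc1cc(OCc2ccccc2)cc(OCc2ccccc2)c1)OCC | intermediate
3 | 2,3,4-trihydroxybenzaldehyde | O=Cc1ccc(O)c(O)c1O | starting material
4 | 2-hydroxy-3,4-bis(methoxymethoxy)benzaldehyde | COCOc1ccc(C=O)c(O)c1OCOC | intermediate
5 | 2-methoxy-3,4-bis(methoxymethoxy)benzaldehyde | COCOc1ccc(C=O)c(OC)c1OCOC | intermediate
6 | 1-{(E)-2-[3,5-bis(benzyloxy)phenyl]ethenyl}-2-methoxy-3,4-bis(methoxymethoxy)benzene | COCOc1ccc(/C=C/c2cc(OCc3ccccc3)cc(OCc3ccccc3)c2)c(OC)c1OCOC | intermediate
7 | 5-{2-[2-methoxy-3,4-bis(methoxymethoxy)phenyl]ethyl}benzene-1,3-diol | COCOc1ccc(CCc2cc(O)cc(O)c2)c(OC)c1OCOC | intermediate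
8 | 3-methylbut-2-enal | CC(C)=CC=O | starting material
9 | ortho-quinone methide dienone: 3-hydroxy-5-{2-[2-methoxy-3,4-bis(methoxymethoxy)phenyl]ethyl}-2-(3-methylbut-2-en-1-ylidene)cyclohexa-3,5-dien-1-one (exocyclic olefin geometry not defined; formed and consumed in step 6) | COCOc1ccc(CCC2=CC(=O)C(=CC=C(C)C)C(O)=C2)c(OC)c1OCOC | intermediate
10 | 7-{2-[2-methoxy-3,4-bis(methoxymethoxy)phenyl]ethyl}-2,2-dimethyl-2H-chromen-5-ol | COCOc1ccc(CCc2cc(O)c3C=CC(C)(C)Oc3c2)c(OC)c1OCOC | intermediate
11 | 5-methoxy-7-{2-[2-methoxy-3,4-bis(methoxymethoxy)phenyl]ethyl}-2,2-dimethyl-2H-chromene | COCOc1ccc(CCc2cc(OC)c3C=CC(C)(C)Oc3c2)c(OC)c1OCOC | intermediate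
12 | 3-methoxy-5-{2-[2-methoxy-3,4-bis(methoxymethoxy)phenyl]ethyl}-2-(3-methylbut-2-en-1-yl)phenol | COCOc1ccc(CCc2cc(O)c(CC=C(C)C)c(OC)c2)c(OC)c1OCOC | intermediate
13 | 1-{2-[3,5-dimethoxy-4-(3-methylbut-2-en-1-yl)phenyl]ethyl}-2-methoxy-3,4-bis(methoxymethoxy)benzene | COCOc1ccc(CCc2cc(OC)c(CC=C(C)C)c(OC)c2)c(OC)c1OCOC | intermediate
14 | 4-{2-[3,5-dimethoxy-4-(3-methylbut-2-en-1-yl)phenyl]ethyl}-3-methoxybenzene-1,2-diol | COc1cc(CCc2ccc(O)c(O)c2OC)cc(OC)c1CC=C(C)C | intermediate
15 | 4-{2-[3,5-dimethoxy-4-(3-methylbut-2-en-1-yl)phenyl]ethyl}-2-hydroxy-3-methoxyphenyl acetate | COc1cc(CCc2ccc(OC(C)=O)c(O)c2OC)cc(OC)c1CC=C(C)C | target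

**Step count and risks**

Total step count: 11.
Longest linear sequence: 10 steps (3 → 4 → 5 → 6 → 7 → 10 → 11 → 12 → 13 → 14 → 15; steps 2 to 11).

Steps most likely to fail:

Step 6. Attack of the iminium ion at the ring A carbons ortho to the bridge instead of at C4, and a second annulation on the remaining phenol, would erode the annulation. The fallback replaces the annulation by a halogen handle. It sets out from 7: iodination at the carbon between the two hydroxyls (I2, NaHCO3, THF–H2O, 0 °C) should give 2-iodo-5-{2-[2-methoxy-3,4-bis(methoxymethoxy)phenyl]ethyl}benzene-1,3-diol F1. O-Methylation of both phenols (MeI, K2CO3, DMF) should give 1-[2-(4-iodo-3,5-dimethoxyphenyl)ethyl]-2-methoxy-3,4-bis(methoxymethoxy)benzene F2. Iodine–lithium exchange (n-BuLi, THF, −78 °C), which is faster than any directed deprotonation on ring B, followed by allylation with 1-bromo-3-methylbut-2-ene in the presence of CuBr·SMe2 (cat.), brings the sequence back to the route at 13.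

Step 8. Protonation of the allyl anion at its tertiary terminus (giving the conjugated 3-methylbut-1-enyl isomer), over-reduction of the olefin, or reductive loss of an alkoxy group from the tri-oxygenated ring B may accompany the cleavage. The fallback avoids electron transfer altogether. It sets out from 7: a surface-templated Friedel–Crafts ortho-allylation with 3-methylbut-2-en-1-ol on acidic Al2O3 in refluxing 1,2-dichloroethane should place the prenyl group on the carbon flanked by both hydroxyls and give 5-{2-[2-methoxy-3,4-bis(methoxymethoxy)phenyl]ethyl}-2-(3-methylbut-2-en-1-yl)benzene-1,3-diol F3. Double O-methylation (MeI, K2CO3, DMF) then returns to the route at 13.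

Step 11. Acylation of both phenols or of the 3'-hydroxyl, and acyl migration between the neighbouring oxygens, may blur the mono-acetylation. The fallback delivers exactly one acetyl group per catechol through a cyclic orthoester. It sets out from 14: exchange with trimethyl orthoacetate (CC(OC)(OC)OC) under catalytic pyridinium p-toluenesulfonate in CH2Cl2 should give racemic 5-{2-[3,5-dimethoxy-4-(3-methylbut-2-en-1-yl)phenyl]ethyl}-2,4-dimethoxy-2-methyl-1,3-benzodioxole F4. Mild hydrolytic opening (aq. AcOH, THF, rt) should release the more crowded 3'-oxygen and leave the acetate on 4'-O, returning to the route at 15. Any 3'-acetate could be funnelled to the less hindered ester by 1,2-acyl shift with a trace of triethylamine.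

**Further compounds**

F1 | step 6 | 2-iodo-5-{2-[2-methoxy-3,4-bis(methoxymethoxy)phenyl]ethyl}benzene-1,3-diol | COCOc1ccc(CCc2cc(O)c(I)c(O)c2)c(OC)c1OCOC
F2 | step 6 | 1-[2-(4-iodo-3,5-dimethoxyphenyl)ethyl]-2-methoxy-3,4-bis(methoxymethoxy)benzene | COCOc1ccc(CCc2cc(OC)c(I)c(OC)c2)c(OC)c1OCOC
F3 | step 8 | 5-{2-[2-methoxy-3,4-bis(methoxymethoxy)phenyl]ethyl}-2-(3-methylbut-2-en-1-yl)benzene-1,3-diol | COCOc1ccc(CCc2cc(O)c(CC=C(C)C)c(O)c2)c(OC)c1OCOC
F4 | step 11 | 5-{2-[3,5-dimethoxy-4-(3-methylbut-2-en-1-yl)phenyl]ethyl}-2,4-dimethoxy-2-methyl-1,3-benzodioxole (racemic) | COc1cc(CCc2ccc3OC(C)(OC)Oc3c2OC)cc(OC)c1CC=C(C)C
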